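**Plan**
1. Cuts, in order: the three phenol O–H bonds (masked as MOM ethers); the ring–C(=O) bond of the isobutyryl group; the C3–O bond of the side-chain carbinol (traced back to C3–B); the C2–C3 bond ArCH2CH2–C(OH)(CH3), which splits the molecule into a primary arylethyl boronic ester and a lithiated ester of sulcatol; last the ring–C1 bond (aryllithium + ethylene oxide).
2. Forward: no ring is built, since the benzene ring is bought as phloroglucinol. The chain is joined ring–C1/C2 (steps 1–4), C2–C3 (step 7), C–B to C–O (step 8), ring–acyl (step 9), and the phenols are released in step 10.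
3. Enabling feature: C3 carries O, CH3 and two CH2 groups. Without the arylethyl CH2 it is the secondary carbinol carbon of 6-methylhept-5-en-2-ol. An ester on its own oxygen directs lithiation of that C–H, and the same C–O bond then leaves during a 1,2-shift from boron. The C6=C7 alkene lies 4,5 to the carbanion, and the migrating C2 is an unbranched CH2 without a β-leaving group.
4. Helpers: the 2,4,6-triisopropylbenzoate (directing and leaving group) is expelled in the key step itself. The neopentyl glycol boron unit is exchanged for OH in step 8.
5. Second feature: with O on ring C2, C4 and C6, every free ring C–H of the MOM ethers lies between two acetal oxygens and has only symmetry-equivalent partners. Both ring–carbon bonds therefore come from directed ortho-metalation with no regiochemical question.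
6. Stereochemistry: the single centre (3S) comes from enzymatic reduction of sulcatone to (R)-sulcatol and is inverted to (S) in the Mitsunobu esterification. It is then carried stereospecifically through lithiation (retention), borylation (retention), 1,2-shift (inversion) and oxidation (retention).

Key step: step 7

Remark: the side chain is numbered from the benzylic CH2 (C1). The CIP order at C3 is OH > CH2CH2Ar > CH2CH2CH=C > CH3, so the given SMILES is the (3S) isomer.

Step 1
Reactants: 1 phloroglucinol
Product: 2 1,3,5-tris(methoxymethoxy)benzene
Conditions: NaH (3.6 equiv), MOMCl (3.6 equiv), DMF, 0 °C to rt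
Reagents that add atoms: chloromethyl methyl ether (MOMCl), COCCl
Why: Williamson O-alkylation of the phenoxide with the hard electrophile MOMCl, which favours O- over C-alkylation and gives acetals that survive organolithiums, base and alkaline peroxide and later direct the metalations.

Step 2
Reactants: 2 1,3,5-tris(methoxymethoxy)benzene
Product: 4 2-[2,4,6-tris(methoxymethoxy)phenyl]ethanol, via aryllithium 3 (not isolated)
Conditions: nBuLi (1.1 equiv), THF, 0 °C; ethylene oxide (3 equiv), 0 °C to rt; H2O
Reagents that add atoms: ethylene oxide, C1CO1
Why: Directed ortho-metalation at one of three equivalent C–H bonds, each flanked by two OMOM groups, gives a single aryllithium that opens ethylene oxide by SN2 and so adds C1 and C2 of the side chain.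

Step 3
Reactants: 4 2-[2,4,6-tris(methoxymethoxy)phenyl]ethanol
Product: 5 2-(2-bromoethyl)-1,3,5-tris(methoxymethoxy)benzene
Conditions: CBr4, PPh3, CH2Cl2, 0 °C
Reagents that add atoms: carbon tetrabromide, BrC(Br)(Br)Br
Why: Appel reaction, an SN2 displacement on the alkoxyphosphonium salt of a primary alcohol under nearly neutral conditions that leave the MOM acetals intact.

Step 4
Reactants: 5 2-(2-bromoethyl)-1,3,5-tris(methoxymethoxy)benzene
Product: 6 5,5-dimethyl-2-{2-[2,4,6-tris(methoxymethoxy)phenyl]ethyl}-1,3,2-dioxaborinane
Conditions: B2neop2 (1.5 equiv), CuI (10 mol %), PPh3 (13 mol %), LiOMe (2 equiv), DMF, rt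
Reagents that add atoms: bis(neopentyl glycolato)diboron (B2neop2), CC1(C)COB(OC1)B1OCC(C)(C)CO1
Why: Copper-catalysed borylation of a primary alkyl bromide with a diboron reagent (substitution by a boryl-copper species), run with B2neop2 because the unhindered neopentyl glycol ester is the boron partner that the hindered carbanion of step 7 accepts.

Step 5
Reactants: 7 6-methylhept-5-en-2-one (sulcatone)
Product: 8 (R)-6-methylhept-5-en-2-ol, (R)-sulcatol
Conditions: (R)-selective alcohol dehydrogenase from Lactobacillus kefir, NADP+ (cat.), MgCl2, iPrOH (co-substrate), phosphate buffer pH 7, 30 °C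
Reagents that add atoms: none
Why: Enzymatic asymmetric ketone reduction with isopropanol-coupled cofactor recycling, in which the anti-Prelog enzyme delivers hydride to the si face of the methyl ketone and so sets the (R) carbinol centre without touching the isolated alkene.

Step 6
Reactants: 8 (R)-sulcatol
Product: 9 (2S)-6-methylhept-5-en-2-yl 2,4,6-triisopropylbenzoate
Conditions: 2,4,6-triisopropylbenzoic acid, PPh3, DIAD, THF, 0 °C to rt
Reagents that add atoms: 2,4,6-triisopropylbenzoic acid, CC(C)c1cc(C(C)C)c(C(=O)O)c(C(C)C)c1
Why: Mitsunobu esterification, in which the carboxylate displaces the alkoxyphosphonium group by SN2 with inversion, so that (R)-8 gives (S)-9 and the shielded carbonyl group of the acid need not be attacked by the alcohol.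

Step 7
Reactants: 9 (2S)-6-methylhept-5-en-2-yl 2,4,6-triisopropylbenzoate; 6 5,5-dimethyl-2-{2-[2,4,6-tris(methoxymethoxy)phenyl]ethyl}-1,3,2-dioxaborinane
Product: 12 2-{(3R)-3,7-dimethyl-1-[2,4,6-tris(methoxymethoxy)phenyl]oct-6-en-3-yl}-5,5-dimethyl-1,3,2-dioxaborinane, via lithiated benzoate 10 (not isolated), via lithium boronate complex 11 (not isolated)
Conditions: 9, sBuLi (1.6 equiv), TMEDA (6 equiv), CPME, −60 °C, 2 h; 6 (about 2 equiv, to match the surplus of sBuLi) in CPME, −60 °C, 1 h; then rt to 50 °C; H2O
Reagents that add atoms: none
Why: sBuLi/TMEDA, held by the carbonyl oxygen of the benzoate (complex-induced proximity effect), removes the carbinol C–H of 9 with retention to give the configurationally stable tertiary α-oxy-organolithium 10, which adds to the vacant orbital of boron in 6 with retention to give boronate 11, and on warming the arylethyl CH2 shifts from boron to carbon anti-periplanar to the departing benzoate (1,2-metalate rearrangement, inversion at carbon), which makes the C2–C3 bond and joins the two halves. The closest known reaction type is the lithiation–borylation of unactivated secondary dialkyl 2,4,6-triisopropylbenzoates with neopentyl glycol boronic esters, applied here to a new pair of partners. No ring is closed. The one new stereocentre, the fully substituted C3, is controlled only by the carbinol centre of 9: retention, retention and inversion amount, once boron has become oxygen, to replacement of the carbinol hydrogen of (S)-sulcatol by the arylethyl group with retention, so (S)-9 gives (R)-12 and then (S)-13. The step needs α-deprotonation rather than attack on the ester, acyl shift, allylic metalation or carbolithiation, which is secured by the two ortho isopropyl groups that shield the carbonyl group, by the directing effect of that carbonyl group and by the place of the C6=C7 alkene, 4,5 to the carbanion, from where only 4-exo or 5-endo closure would be open. It also needs capture at boron rather than metalation of the MOM-flanked ring C–H of 6, and carbon rather than oxygen migration, which the fast ate-complex formation at the unhindered dioxaborinane, the good benzoate leaving group and the unbranched migrating CH2 without a β-leaving group should secure.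

Step 8
Reactants: 12 tertiary boronic ester
Product: 13 (3S)-3,7-dimethyl-1-[2,4,6-tris(methoxymethoxy)phenyl]oct-6-en-3-ol
Conditions: 30% H2O2, 2 M NaOH, THF, 0 °C to rt
Reagents that add atoms: hydrogen peroxide, OO
Why: Stereoretentive oxidation of the C–B bond (hydroperoxide adds to boron and carbon shifts to oxygen with retention) turns (R)-12 into (S)-13, while alkaline peroxide neither epoxidises the unactivated alkene nor cleaves the MOM acetals.

Step 9
Reactants: 13 (3S)-3,7-dimethyl-1-[2,4,6-tris(methoxymethoxy)phenyl]oct-6-en-3-ol
Product: 15 1-{3-[(3S)-3-hydroxy-3,7-dimethyloct-6-enyl]-2,4,6-tris(methoxymethoxy)phenyl}-2-methylpropan-1-one, via dilithio species 14 (not isolated)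
Conditions: nBuLi (2.3 equiv), THF, 0 °C; iPrC(O)N(OMe)Me (1.5 equiv), −78 °C to rt; H2O
Reagents that add atoms: N-methoxy-N-methylisobutyramide, CC(C)C(=O)N(C)OC
Why: After the carbinol is deprotonated, directed ortho-metalation takes one of the two equivalent ring C–H bonds between two OMOM groups, and the aryllithium is acylated in a Weinreb ketone synthesis, whose chelated tetrahedral intermediate stops over-addition and whose amide does not acylate the tertiary alkoxide.

Step 10
Reactants: 15 tris-MOM ketone
Product: 17 1-{2,4,6-trihydroxy-3-[(3S)-3-hydroxy-3,7-dimethyloct-6-enyl]phenyl}-2-methylpropan-1-one (target), via tetrakis(trimethylsilyl) ether 16 (not isolated)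
Conditions: TMSOTf (8 equiv), 2,2′-bipyridyl (12 equiv), CH3CN, 0 °C to rt; then H2O, rt
Reagents that add atoms: none
Why: Silyl triflate/2,2′-bipyridyl cleavage of aromatic MOM ethers turns each ArO–CH2OMe into ArO–SiMe3 while bipyridyl takes up the methoxymethyl cation and buffers the medium, the carbinol is covered as its silyl ether meanwhile, and water then frees all four hydroxy groups without a strong acid that could ionise C3, close a chroman or add to the alkene.

**Compound list**
1 | phloroglucinol | Oc1cc(O)cc(O)c1 | starting material
2 | 1,3,5-tris(methoxymethoxy)benzene | COCOc1cc(OCOC)cc(OCOC)c1 | intermediate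
3 | 2,4,6-tris(methoxymethoxy)phenyllithium | [Li]c1c(OCOC)cc(OCOC)cc1OCOC | intermediate
4 | 2-[2,4,6-tris(methoxymethoxy)phenyl]ethanol | OCCc1c(OCOC)cc(OCOC)cc1OCOC | intermediate
5 | 2-(2-bromoethyl)-1,3,5-tris(methoxymethoxy)benzene | BrCCc1c(OCOC)cc(OCOC)cc1OCOC | intermediate
6 | 5,5-dimethyl-2-{2-[2,4,6-tris(methoxymethoxy)phenyl]ethyl}-1,3,2-dioxaborinane | CC1(C)COB(CCc2c(OCOC)cc(OCOC)cc2OCOC)OC1 | intermediate
7 | 6-methylhept-5-en-2-one (sulcatone) | CC(=O)CCC=C(C)C | starting material
8 | (R)-6-methylhept-5-en-2-ol | CC(C)=CCC[C@@H](C)O | intermediate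
9 | (2S)-6-methylhept-5-en-2-yl 2,4,6-triisopropylbenzoate | CC(C)=CCC[C@H](C)OC(=O)c1c(C(C)C)cc(C(C)C)cc1C(C)C | intermediate
10 | (2S)-2-lithio-6-methylhept-5-en-2-yl 2,4,6-triisopropylbenzoate | CC(C)=CCC[C@]([Li])(C)OC(=O)c1c(C(C)C)cc(C(C)C)cc1C(C)C | intermediate
11 | lithium [(2S)-6-methyl-2-(2,4,6-triisopropylbenzoyloxy)hept-5-en-2-yl]{2-[2,4,6-tris(methoxymethoxy)phenyl]ethyl}(neopentyl glycolato)borate | CC(C)=CCC[C@]([B-]1(CCc2c(OCOC)cc(OCOC)cc2OCOC)OCC(C)(C)CO1)(C)OC(=O)c1c(C(C)C)cc(C(C)C)cc1C(C)C.[Li+] | intermediate
12 | 2-{(3R)-3,7-dimethyl-1-[2,4,6-tris(methoxymethoxy)phenyl]oct-6-en-3-yl}-5,5-dimethyl-1,3,2-dioxaborinane | CC(C)=CCC[C@@](B1OCC(C)(C)CO1)(C)CCc1c(OCOC)cc(OCOC)cc1OCOC | intermediate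
13 | (3S)-3,7-dimethyl-1-[2,4,6-tris(methoxymethoxy)phenyl]oct-6-en-3-ol | CC(C)=CCC[C@](C)(O)CCc1c(OCOC)cc(OCOC)cc1OCOC | intermediate
14 | ring-lithiated lithium alkoxide of 13 | CC(C)=CCC[C@](C)(O[Li])CCc1c(OCOC)cc(OCOC)c([Li])c1OCOC | intermediate
15 | 1-{3-[(3S)-3-hydroxy-3,7-dimethyloct-6-enyl]-2,4,6-tris(methoxymethoxy)phenyl}-2-methylpropan-1-one | CC(C)=CCC[C@](C)(O)CCc1c(OCOC)cc(OCOC)c(C(=O)C(C)C)c1OCOC | intermediate
16 | tetrakis(trimethylsilyl) ether of the target | CC(C)=CCC[C@](C)(O[Si](C)(C)C)CCc1c(O[Si](C)(C)C)cc(O[Si](C)(C)C)c(C(=O)C(C)C)c1O[Si](C)(C)C | intermediate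
17 | 1-{2,4,6-trihydroxy-3-[(3S)-3-hydroxy-3,7-dimethyloct-6-enyl]phenyl}-2-methylpropan-1-one | CC(C)=CCC[C@](C)(O)CCc1c(O)cc(O)c(C(=O)C(C)C)c1O | target

Total step count: 10. Longest linear sequence: 8 steps (1–4, then 7–10, from phloroglucinol).

**Steps most likely to fail**

Step 7. Deprotonation of the unactivated benzoate may stay incomplete. Surplus sBuLi may use up the boronic ester or metalate its ring. Reversible formation of the crowded ate complex may erode the transfer of configuration.
The fallback buys the carbinol centre and makes the ring–C1 bond instead. It sets out from 2 and comes back at 13.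
- Compound 2 is lithiated as in step 2 and quenched with iodine to give 2-iodo-1,3,5-tris(methoxymethoxy)benzene F1.
- Commercial (S)-(+)-linalool F2 is hydroborated with 9-BBN in THF at its monosubstituted vinyl group, which reacts much faster than the trisubstituted alkene. This gives the B-alkyl-9-BBN adduct of (S)-linalool F3.
- A B-alkyl Suzuki–Miyaura coupling of F3 with F1 (Pd(OAc)2/SPhos, aqueous K3PO4, THF, 60 °C) gives 13 with the stereocentre untouched.

Step 10. During the hydrolytic stage the released formaldehyde may condense with the free ring position of the liberated acylphloroglucinol. The weakly acidic water may also start ionisation at C3, with closure to a chroman and loss of configuration. The most crowded acetal may be cleaved incompletely.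
The fallback separates acetal cleavage from release of the phenols. It sets out from 15 and comes back at 17.
- TESOTf/2,2′-bipyridyl in CH3CN exchanges the three MOM groups for triethylsilyl groups and silylates the carbinol, giving the tetrakis(triethylsilyl) ether F5.
- F5 survives the aqueous wash that removes all formaldehyde-derived material, and it is purified.
- Buffered fluoride (Et3N·3HF or TBAF/AcOH, THF, rt) then frees the four hydroxy groups in the absence of acid and of any formaldehyde source.

Step 9. Acyl transfer from the branched Weinreb amide to the doubly ortho-substituted aryllithium may be slow. Base-induced breakdown of the amide and proton return would then compete.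
The fallback changes the oxidation level of the electrophile. It sets out from 13 and comes back at 15.
- The dilithio species 14 is trapped with the small, reactive isobutyraldehyde to give 1-{3-[(3S)-3-hydroxy-3,7-dimethyloct-6-enyl]-2,4,6-tris(methoxymethoxy)phenyl}-2-methylpropan-1-ol F4, as both epimers at the new benzylic carbinol.
- The secondary alcohol alone is oxidised with Dess–Martin periodinane (NaHCO3, CH2Cl2), which merges the epimers into 15.

Further compounds
F1 | step 7 | 2-iodo-1,3,5-tris(methoxymethoxy)benzene | COCOc1cc(OCOC)c(I)c(OCOC)c1
F2 | step 7 | (S)-(+)-linalool (purchased) | CC(C)=CCC[C@](C)(O)C=C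
F3 | step 7 | 9-[(3R)-3-hydroxy-3,7-dimethyloct-6-enyl]-9-borabicyclo[3.3.1]nonane (B-alkyl-9-BBN adduct of (S)-linalool) | CC(C)=CCC[C@](C)(O)CCB1C2CCCC1CCC2
F4 | step 9 | 1-{3-[(3S)-3-hydroxy-3,7-dimethyloct-6-enyl]-2,4,6-tris(methoxymethoxy)phenyl}-2-methylpropan-1-ol (both benzylic epimers) | CC(C)=CCC[C@](C)(O)CCc1c(OCOC)cc(OCOC)c(C(O)C(C)C)c1OCOC
F5 | step 10 | tetrakis(triethylsilyl) ether of the target | CC(C)=CCC[C@](C)(O[Si](CC)(CC)CC)CCc1c(O[Si](CC)(CC)CC)cc(O[Si](CC)(CC)CC)c(C(=O)C(C)C)c1O[Si](CC)(CC)CC
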